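I decided to follow G, not E, since both earlier runs charged E at 0.36 M and differed in G.

all flasks: E 0.36 M; Q 1 mol%
- dawn: G 0.34 equiv; run made earlier
- dusk: G 0.59 equiv; run made earlier
- green: G 1.10 equiv; time 2.5 h
- ochre: G 0.280 equiv; time 2.5 h

| run | time / min | J / % |
|---|---|---|
| dawn | 10.0 | 0.2 |
| dawn | 25.0 | 1.5 |
| dawn | 50.0 | 3.5 |
| dawn | 80.0 | 5.2 |
| dusk | 10.0 | 2.9 |
| dusk | 25.0 | 2.4 |
| dusk | 50.0 | 5.1 |
| dusk | 80.0 | 8.5 |

(scatter of a reading: 1 percentage point)



- which of the two ends with the higher amount of J, in percent of the E charged ("neither" if they lie within 2 percentage points) (green / ochre / neither)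
- J at the end, in percent of the E charged, green
- J at the end, in percent of the E charged, ochre

I divided each last reading, at 80.0 min, by its charge of G. The dawn run had turned 15.3% of its G into J, and the dusk run 14.4%. I read these as one share, given the scatter of 1 percentage point on each reading. With E and Q charged the same and at the same time, a pseudo-first-order loss of G gives one share from different charges. So I took any fast catalyst step as settled and let one slow step consume G.

That left two times. One is the G lifetime, the time in which G falls by a factor of e at this loading of Q: 8.29 h. The other is the run, 2.5 h, which is shorter, with a ratio of 0.301. This ratio gave a share of 26.0%, which I applied to the charges of green and ochre as an estimate for these two flasks. My reckoning was therefore 28.6% for green and 7.29% for ochre.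

The forecast took “first order in each of E and G” and said green, with 26% (18% to 32%) and 7.5% (5.5% to 10%). My green stood above its value, and my ochre just below.

Green gave 26.6% and ochre 7.91%, so green ended higher.

    E + Q → X (k = 0.0860 L mol⁻¹ s⁻¹)
    G + X → D (k = 0.0110 L mol⁻¹ s⁻¹)
    D → Q + J (k = 0.0280 s⁻¹)

At the end of green, 79.1% of the catalyst stood as X, the resting state, and 75.7% of G remained, against my 74.0%. I then took the lifetime as inverse to Q for green's neighbour with 4 mol% of Q, which made it 2.07 h. That left 29.9% of G by my reckoning. The neighbour held 32.3% of G, with J at 74.3%.

(The numbers in the tables are calculated on assumed constants, and the scatter is random.)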